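**Ring and atom labels used throughout.** Ring A is the 2,6-dioxygenated ring of the first ketone. Ring B is the catechol with the chain on B1, ring C on B2 and oxygen on B4 and B5. Ring C has C1 bonded to B2, oxygen on C4 and C6 and the acyl group on C5. Ring D is the terminal catechol.

## Structural features

Giganteone A is an unsymmetrical dimer of two 1,9-diarylnonan-1-one units. Ring A (a 2,6-dihydroxyphenyl ketone) is linked through CO–(CH2)8 to catechol ring B, and ring C (a second 2,6-dihydroxyphenyl ketone) is linked through another CO–(CH2)8 chain to catechol ring D. The halves are joined by a single biaryl bond, B2–C1, which makes ring B 1,2,4,5-tetrasubstituted and ring C 1,2,3,4-tetrasubstituted with C1, C6, C5 and C4 contiguous. There are no stereocentres, and the biaryl axis has only two ortho substituents (the B1 chain and the C6 hydroxyl), so it rotates freely and no stereochemical element has to be controlled. The fragile groups are the two catechols, which autoxidise to o-quinones, and the two acylresorcinols with their enolisable α-CH2 groups; all eight phenols must stay masked until the end. The real difficulty is regiochemical: four electron-rich rings of similar reactivity rule out late electrophilic substitution, and B2–C1 joins two electron-rich, ortho-substituted rings. The key step uses the fact that B1 and B2 are adjacent and carry the only carbon substituents, while B4 and B5 carry the two oxygens and B3 and B6 are CH. B1–B2 therefore maps onto an internal alkyne and B3–B4–B5–B6 onto a symmetrical 2,3-dioxygenated butadiene.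

## Logic of the disconnections

**22 to 21.** The eight O–CH3 bonds are cut. One small, robust ether type survives organolithiums, palladium, the cobalt/zinc system and a quinone oxidant, so a single group serves all eight phenols. The forward step must be an exhaustive ether cleavage that leaves both ketones and both chains untouched and keeps air away from the freed catechols.

**21 to 20.** Two hydrogens are added back at B3 and B6. The arene lies one oxidation level above the cycloadduct, so ring B is traced to its cyclohexa-1,4-diene. The forward dehydrogenation must take hydrogen from the doubly allylic ring positions only and not from the benzylic CH2 groups of the chains.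

**20 to 18 and 19.** B1–B6 and B2–B3 are cut. This removes ring B altogether and turns the difficult biaryl bond B2–C1 into an ordinary aryl–alkyne bond. Because 19 is symmetrical, no regiochemical question arises. The forward step must make an unactivated, hindered internal alkyne react as a dienophile in the presence of two ketones.

**18 to 10 and 17.** The bond between C1 of ring C and the alkyne carbon is cut. This gives two fragments of similar size and makes the route convergent. The forward coupling needs a halogen on C1 of ring C and nowhere else, and must tolerate both enolisable ketones.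

**10 to 8 and 7 (through 9).** The bond between C5 of ring C and its carbonyl carbon is cut. The carbonyl sits between two methoxy groups, which is the natural site of a directed metalation. The bromine is carried in with 8 rather than introduced afterwards, because in a bromine-free analogue of 10 rings C and D would be about equally activated towards an electrophile. The forward step needs a base that removes the proton between the methoxy groups without touching the C–Br bond, and an acyl donor that stops at the ketone.

**7 to 5, 4, and then 1 and 2 (through 6 and 3).** The amide is traced to the acid 5, the saturated chain to the alkene 4, and the C8=C9 bond is cut to give 1 and 2. The whole ring D chain then comes from a C1 aldehyde and a C8 phosphonium unit. Double-bond geometry is irrelevant because it is erased.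

**17 to 14 and 13 (through 15 and 16), and 13 to 11 (through 12).** The aryl–carbonyl bond of ring A is cut in the same way as for ring C. The chain, its alkyne terminus and the two future ring B carbons all come from 11. The forward step must cope with the acidic alkyne C–H of 13, which consumes one equivalent of 15.

## Other disconnections considered

**Alternative 1:** Ring C is built instead of ring B, by cutting C6–C5, C6–C1 and C3–C4.
- **Forward step.** Irradiation of the styryl diazo ketone A2 (ring B with its ester chain already attached) would trigger a Wolff rearrangement to an arylvinylketene. This would add to the ethoxyalkyne A3 by [2+2] addition, the vinylcyclobutenone would open in a four-electron process, and the dienylketene would close in a six-electron process to give phenol A1 (a Danheiser-type benzannulation).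
- **In its favour.** The contiguous C1/C6/C5/C4 pattern is fixed by the polarity of the ynol ether, B2–C1 exists before the ring is made, and no metal is needed.
- **Against it here.** Ring B must first be prepared as a 1,2,4,5-tetrasubstituted cinnamoyl derivative, so its regiochemical problem is only moved. A3 is an acid-sensitive ynol ether with a silyloxy stereocentre and needs its own multi-step synthesis. Styryl diazo ketones can isomerise or cyclise under irradiation. After A1 the carbinol must still be unmasked and oxidised, the phenol and ethyl ether handled, and ring A attached to the ester, roughly six further operations.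
- **Comparison.** Both plans build one benzene ring from an alkyne. The chosen plan builds the ring whose symmetrical dioxygenation removes all regiochemical questions, and it reaches the key step with both ketone chains and ring A complete. On regiocontrol of ring C the alternative is the equal of the chosen plan, which obtains the pattern by directed metalation. It is the better plan in one respect: the arene forms at the correct oxidation level and needs no dehydrogenation. On step count and on the number of sensitive intermediates the chosen plan is expected to be the better.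

**Alternative 2:** The B1–CH2 bond of the ring B chain is cut, and the ring C oxygen at C6 is used as a temporary tether.
- **Forward step.** The biaryl phenol A5 and the keto aldehyde A6 would condense under acid to an aryl oxocarbenium ion. This would attack ring B para to a methoxy group, closing a pyran ring and giving the racemic benzo[c]chromene A4. The benzylic C–O bond would then be cleaved reductively to release the C6 phenol and leave the chain on B1.
- **In its favour.** A5 is available by a routine cross-coupling of simple partners. The position of the chain on ring B is fixed both by the six-membered ring closure and by the para-methoxy group. The key step needs only a Brønsted acid.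
- **Against it here.** A4 carries no acyl chain on ring C. Introducing it later at C5, between the two oxygens, would need a directed metalation that conflicts with the ring A ketone, and a Friedel–Crafts acylation would go to C3 instead. The reductive ether cleavage must also spare an aryl ketone. The stereocentre that is created and destroyed is harmless.
- **Comparison.** For making the biaryl bond the alternative is the better plan, since cross-coupling of two simple arenes is more predictable than catalysis on a hindered alkyne. For placing the ring B chain the two plans are equal, since both are unambiguous. Overall the alternative is expected to be longer and to put its regiochemical risk at the end, whereas the chosen plan carries both acyl chains intact through the ring-forming step.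

**Alternative 3:** Ring A is cut at A1–A6 in a polyketide-like way.
- **Forward step.** Base would deprotonate the carbon between the two ketones of the open-chain silyloxy diketo ester A8. Claisen attack on the terminal ester would close the ring, and loss of silanol would aromatise it to A7, the hexamethyl ether with free ring A hydroxyls.
- **In its favour.** The step is biomimetic and needs no cryogenic organolithium. Ring A arrives unprotected, so only six ethers remain for the final cleavage.
- **Against it here.** Ring A is the simplest part of the molecule and is available in one step from 14. The plan leaves the ring B/ring C problem untouched. A8 is a long, sensitive chain with a second enolisable aryl ketone that offers competing aldol and Claisen pathways.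
- **Comparison.** Both plans make an arene de novo without regiochemical ambiguity, so on that point they are equal. The free ring A hydroxyls are a real, if small, advantage of the alternative at the deprotection stage. In step economy the chosen plan is expected to be much the better, because it spends its ring-forming step on the ring that is otherwise hard to make.

Key step: step 8

**Design remarks.**
- Ring C is halogenated before ring D is attached. An electrophilic bromination of a ring C ketone that already carries the 4-alkylveratrole ring D would face two rings of comparable activation, so the bromine comes in with building block 8.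
- The alkyne C–H of 13 consumes one equivalent of aryllithium. This is supplied on purpose in step 6.

**Assumption.** (7-Carboxyheptyl)triphenylphosphonium bromide 2, 1-bromo-2,4-dimethoxybenzene 8 and 2,3-dimethoxybuta-1,3-diene 19 are taken as purchasable. If 2 were unavailable it would be made in one operation from 8-bromooctanoic acid and PPh3.

## Route

Step 1
Reactants: 1 3,4-dimethoxybenzaldehyde; 2 (7-carboxyheptyl)triphenylphosphonium bromide
Product: 4 (Z)-9-(3,4-dimethoxyphenyl)non-8-enoic acid, via sodium 8-(triphenylphosphoranylidene)octanoate 3 (not isolated)
Conditions: 2 (1.2 equiv), NaN(SiMe3)2 (2.4 equiv), THF, 0 °C; then 1, 0 °C → rt; aq HCl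
Reagents that add atoms: none
Why: Wittig olefination; the first equivalent of base forms the carboxylate and the second the non-stabilised ylide 3, which should give mainly the Z alkene with some E isomer, and the geometry is irrelevant because step 2 saturates the bond; the acid is separated from Ph3PO by base extraction.

Step 2
Reactants: 4 (Z)-9-(3,4-dimethoxyphenyl)non-8-enoic acid (isomer mixture)
Product: 5 9-(3,4-dimethoxyphenyl)nonanoic acid
Conditions: H2 (1 atm), 10% Pd/C, EtOAc, rt
Reagents that add atoms: none
Why: Heterogeneous catalytic hydrogenation of a styrenic alkene; both geometric isomers converge, and the veratrole ring, the ethers and the acid are inert under these conditions.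

Step 3
Reactants: 5 9-(3,4-dimethoxyphenyl)nonanoic acid
Product: 7 9-(3,4-dimethoxyphenyl)-N-methoxy-N-methylnonanamide, via 1-[9-(3,4-dimethoxyphenyl)nonanoyl]imidazole 6 (not isolated)
Conditions: 1,1'-carbonyldiimidazole (1.2 equiv), CH2Cl2, rt; then MeNHOMe·HCl (1.5 equiv), rt
Reagents that add atoms: N,O-dimethylhydroxylamine hydrochloride, CNOC.Cl
Why: Amide formation through the acyl imidazolide; the Weinreb amide is chosen because its chelated tetrahedral adduct stops an aryllithium addition at the ketone stage.

Step 4
Reactants: 8 1-bromo-2,4-dimethoxybenzene; 7 9-(3,4-dimethoxyphenyl)-N-methoxy-N-methylnonanamide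
Product: 10 1-(3-bromo-2,6-dimethoxyphenyl)-9-(3,4-dimethoxyphenyl)nonan-1-one, via (3-bromo-2,6-dimethoxyphenyl)lithium 9 (not isolated)
Conditions: 8 (1.4 equiv), lithium 2,2,6,6-tetramethylpiperidide (1.3 equiv, from 2,2,6,6-tetramethylpiperidine and n-BuLi), THF, −78 °C, 1 h; then 7 (1.0 equiv), −78 → 0 °C; aq NH4Cl
Reagents that add atoms: none
Why: Directed ortho-metalation followed by Weinreb ketone synthesis; the proton of 8 between the two methoxy groups is the most acidic, and a hindered lithium amide removes it without bromine–lithium exchange. In 9 lithium is meta to bromine, so no aryne can form, and 9 adds once to 7 to give the ring C ketone with the bromine already in the correct position.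

Step 5
Reactants: 11 undec-10-ynoic acid
Product: 13 N-methoxy-N-methylundec-10-ynamide, via 1-(undec-10-ynoyl)imidazole 12 (not isolated)
Conditions: 1,1'-carbonyldiimidazole (1.2 equiv), CH2Cl2, rt; then MeNHOMe·HCl (1.5 equiv), rt
Reagents that add atoms: N,O-dimethylhydroxylamine hydrochloride, CNOC.Cl
Why: Weinreb amide formation through the acyl imidazolide, as in step 3; the terminal alkyne is unaffected by these neutral conditions.

Step 6
Reactants: 14 1,3-dimethoxybenzene; 13 N-methoxy-N-methylundec-10-ynamide
Product: 17 1-(2,6-dimethoxyphenyl)undec-10-yn-1-one, via (2,6-dimethoxyphenyl)lithium 15 (not isolated), via lithiated alkynyl amide 16 (not isolated)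
Conditions: 14 (2.7 equiv), n-BuLi (2.5 equiv), THF, 0 °C → rt, 2 h; then 13 (1.0 equiv) added slowly at −78 °C, → −20 °C; aq NH4Cl
Reagents that add atoms: none
Why: Directed ortho-lithiation of 14 at C2 followed by Weinreb ketone synthesis; the first equivalent of 15 removes the acetylenic proton to give 16 and the second adds to the amide. Slow addition of 13 to excess 15 at low temperature keeps 16 away from free amide, and the aqueous quench restores the terminal alkyne.

Step 7
Reactants: 10 1-(3-bromo-2,6-dimethoxyphenyl)-9-(3,4-dimethoxyphenyl)nonan-1-one; 17 1-(2,6-dimethoxyphenyl)undec-10-yn-1-one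
Product: 18 11-{3-[9-(3,4-dimethoxyphenyl)nonanoyl]-2,4-dimethoxyphenyl}-1-(2,6-dimethoxyphenyl)undec-10-yn-1-one
Conditions: 17 (1.2 equiv), Pd(PhCN)2Cl2 (3 mol%), [HP(t-Bu)3]BF4 (6 mol%), CuI (2 mol%), i-Pr2NH, 1,4-dioxane, rt → 45 °C, argon
Reagents that add atoms: none
Why: Sonogashira coupling; the bulky, electron-rich P(t-Bu)3 ligand lets zerovalent palladium insert into the electron-rich, ortho-substituted aryl bromide near room temperature, and the amine base is too weak to disturb either enolisable ketone.

Step 8
Reactants: 18 11-{3-[9-(3,4-dimethoxyphenyl)nonanoyl]-2,4-dimethoxyphenyl}-1-(2,6-dimethoxyphenyl)undec-10-yn-1-one; 19 2,3-dimethoxybuta-1,3-diene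
Product: 20 1-(2,6-dimethoxyphenyl)-9-(2-{3-[9-(3,4-dimethoxyphenyl)nonanoyl]-2,4-dimethoxyphenyl}-4,5-dimethoxycyclohexa-1,4-dien-1-yl)nonan-1-one
Conditions: 19 (3 equiv), CoBr2(dppe) (10 mol%), Zn powder (20 mol%), ZnI2 (20 mol%), CH2Cl2, rt, argon; filtration through basic alumina
Reagents that add atoms: none
Why: Zinc reduces CoBr2(dppe) from divalent to monovalent cobalt and ZnI2 removes the remaining halide, leaving a cationic monovalent cobalt centre whose chelating dppe leaves room for one diene and one alkyne. Diene 19 binds in its s-cis form beside the alkyne of 18, oxidative coupling gives a trivalent cobaltacycle (an allyl–vinyl cobalt species) in which the first new bond (B2–B3 or B1–B6) exists, and reductive elimination forms the second and releases 20 with return to monovalent cobalt. The closest known reaction type is the cobalt-catalysed neutral Diels–Alder reaction of unactivated internal alkynes, aryl alkyl alkynes included, with 2,3-disubstituted buta-1,3-dienes to give cyclohexa-1,4-dienes. Ring B closes by intermolecular formal [4+2] annulation: the alkyne carbons become B1 and B2 and the four diene carbons become B3 to B6. No stereocentre is formed, because B1, B2, B4 and B5 are sp2 and B3 and B6 are CH2. Regiochemistry does not arise because 19 is symmetrical. The selectivity needed is cross-addition over alkyne cyclotrimerisation and diene dimerisation: the internal, ortho-substituted alkyne of 18 trimerises slowly, the excess of 19 keeps cobalt loaded with diene, and the ketones and aryl ethers are not conjugated with the alkyne and remain spectators. The bis(enol ether) 20 is acid-sensitive, so it is freed from zinc salts on basic alumina and used without storage.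

Step 9
Reactants: 20 1-(2,6-dimethoxyphenyl)-9-(2-{3-[9-(3,4-dimethoxyphenyl)nonanoyl]-2,4-dimethoxyphenyl}-4,5-dimethoxycyclohexa-1,4-dien-1-yl)nonan-1-one
Product: 21 1-(2,6-dimethoxyphenyl)-9-(2-{3-[9-(3,4-dimethoxyphenyl)nonanoyl]-2,4-dimethoxyphenyl}-4,5-dimethoxyphenyl)nonan-1-one (giganteone A octamethyl ether)
Conditions: DDQ (1.1 equiv), toluene, 0 °C → rt
Reagents that add atoms: none
Why: Dehydrogenative aromatisation; DDQ abstracts hydride from a doubly allylic CH2 of the cyclohexa-1,4-diene and proton loss gives the arene. This should be far faster than benzylic oxidation of the veratrole-type rings, and the enol ethers become the aryl methyl ethers of ring B.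

Step 10
Reactants: 21 giganteone A octamethyl ether
Product: 22 giganteone A
Conditions: BBr3 (16 equiv), CH2Cl2, −78 °C → rt, argon; ice-water, degassed work-up
Reagents that add atoms: none
Why: Lewis-acid ether cleavage; BBr3 coordinates each ether oxygen and bromide removes the methyl group by SN2. The four ethers flanking the ketones should go first through chelation and the catechol ethers follow at rt; hydrolysis of the aryl borates frees all eight phenols, and exclusion of air during work-up protects the catechols.

## Compound list

1 | 3,4-dimethoxybenzaldehyde | COc1ccc(C=O)cc1OC | starting material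
2 | (7-carboxyheptyl)triphenylphosphonium bromide | OC(=O)CCCCCCC[P+](c1ccccc1)(c1ccccc1)c1ccccc1.[Br-] | starting material
3 | sodium 8-(triphenylphosphoranylidene)octanoate | [Na+].[O-]C(=O)CCCCCCC=P(c1ccccc1)(c1ccccc1)c1ccccc1 | intermediate (not isolated)
4 | (Z)-9-(3,4-dimethoxyphenyl)non-8-enoic acid (accompanied by its E isomer, used as the mixture) | COc1ccc(/C=C\CCCCCCC(=O)O)cc1OC | intermediate
5 | 9-(3,4-dimethoxyphenyl)nonanoic acid | COc1ccc(CCCCCCCCC(=O)O)cc1OC | intermediate
6 | 1-[9-(3,4-dimethoxyphenyl)nonanoyl]imidazole | COc1ccc(CCCCCCCCC(=O)n2ccnc2)cc1OC | intermediate (not isolated)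
7 | 9-(3,4-dimethoxyphenyl)-N-methoxy-N-methylnonanamide | COc1ccc(CCCCCCCCC(=O)N(C)OC)cc1OC | intermediate
8 | 1-bromo-2,4-dimethoxybenzene | COc1ccc(Br)c(OC)c1 | starting material
9 | (3-bromo-2,6-dimethoxyphenyl)lithium | [Li]c1c(OC)ccc(Br)c1OC | intermediate (not isolated)
10 | 1-(3-bromo-2,6-dimethoxyphenyl)-9-(3,4-dimethoxyphenyl)nonan-1-one | COc1ccc(Br)c(OC)c1C(=O)CCCCCCCCc1ccc(OC)c(OC)c1 | intermediate
11 | undec-10-ynoic acid | C#CCCCCCCCCC(=O)O | starting material
12 | 1-(undec-10-ynoyl)imidazole | C#CCCCCCCCCC(=O)n1ccnc1 | intermediate (not isolated)
13 | N-methoxy-N-methylundec-10-ynamide | C#CCCCCCCCCC(=O)N(C)OC | intermediate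
14 | 1,3-dimethoxybenzene | COc1cccc(OC)c1 | starting material
15 | (2,6-dimethoxyphenyl)lithium | [Li]c1c(OC)cccc1OC | intermediate (not isolated)
16 | {11-[methoxy(methyl)amino]-11-oxoundec-1-yn-1-yl}lithium (lithiated alkynyl amide) | [Li]C#CCCCCCCCCC(=O)N(C)OC | intermediate (not isolated)
17 | 1-(2,6-dimethoxyphenyl)undec-10-yn-1-one | C#CCCCCCCCCC(=O)c1c(OC)cccc1OC | intermediate
18 | 11-{3-[9-(3,4-dimethoxyphenyl)nonanoyl]-2,4-dimethoxyphenyl}-1-(2,6-dimethoxyphenyl)undec-10-yn-1-one | COc1ccc(C#CCCCCCCCCC(=O)c2c(OC)cccc2OC)c(OC)c1C(=O)CCCCCCCCc1ccc(OC)c(OC)c1 | intermediate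
19 | 2,3-dimethoxybuta-1,3-diene | C=C(OC)C(OC)=C | starting material
20 | 1-(2,6-dimethoxyphenyl)-9-(2-{3-[9-(3,4-dimethoxyphenyl)nonanoyl]-2,4-dimethoxyphenyl}-4,5-dimethoxycyclohexa-1,4-dien-1-yl)nonan-1-one | COC1=C(OC)CC(-c2ccc(OC)c(C(=O)CCCCCCCCc3ccc(OC)c(OC)c3)c2OC)=C(CCCCCCCCC(=O)c2c(OC)cccc2OC)C1 | intermediate
21 | 1-(2,6-dimethoxyphenyl)-9-(2-{3-[9-(3,4-dimethoxyphenyl)nonanoyl]-2,4-dimethoxyphenyl}-4,5-dimethoxyphenyl)nonan-1-one (giganteone A octamethyl ether) | COc1cc(CCCCCCCCC(=O)c2c(OC)cccc2OC)c(-c2ccc(OC)c(C(=O)CCCCCCCCc3ccc(OC)c(OC)c3)c2OC)cc1OC | intermediate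
22 | giganteone A | O=C(CCCCCCCCc1cc(O)c(O)cc1-c1ccc(O)c(C(=O)CCCCCCCCc2ccc(O)c(O)c2)c1O)c1c(O)cccc1O | target

## Step count and risks

Total step count: 10. Longest linear sequence: 8 steps (steps 1, 2, 3, 4, 7, 8, 9, 10). Steps 5 and 6 form the second branch.

**Step 8 (key step).**
- **What may go wrong:** the many ether and ketone donors of 18 may slow or deactivate the cobalt catalyst, the hindered ortho-substituted alkyne may react slowly, and the electron-rich diene may oligomerise under ZnI2 before cross-addition.
- **Fallback:** it sets out from 7 and returns at 21, with ring B taken from a preformed arene and the biaryl bond made by cross-coupling.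
  - Bromination of 7 (NBS, MeCN, 0 °C → rt) para to a methoxy group and ortho to the chain should give 9-(2-bromo-4,5-dimethoxyphenyl)-N-methoxy-N-methylnonanamide F1.
  - Addition of 15 (from 14 and n-BuLi) at −78 °C gives 9-(2-bromo-4,5-dimethoxyphenyl)-1-(2,6-dimethoxyphenyl)nonan-1-one F2.
  - Miyaura borylation (bis(pinacolato)diboron, Pd(dppf)Cl2, KOAc, dioxane, 90 °C) gives 1-(2,6-dimethoxyphenyl)-9-[4,5-dimethoxy-2-(4,4,5,5-tetramethyl-1,3,2-dioxaborolan-2-yl)phenyl]nonan-1-one F3.
  - Suzuki coupling of F3 with 10 (Pd(OAc)2, SPhos, K3PO4, toluene/water, 90 °C) gives 21.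
  - This path also bypasses steps 7 and 9.

**Step 4.**
- **What may go wrong:** metalation may be incomplete or may occur next to bromine, leading to aryne formation, and the hindered aryllithium may enolise the amide instead of adding to it.
- **Fallback:** it sets out from 14 and returns at 10, replacing deprotonation by halogen–metal exchange.
  - 15 (from 14 and n-BuLi) is quenched with I2 to give 2-iodo-1,3-dimethoxybenzene F4.
  - Bromination (NBS, MeCN) para to a methoxy group gives 1-bromo-3-iodo-2,4-dimethoxybenzene F5.
  - Iodine–magnesium exchange with i-PrMgCl·LiCl (THF, −20 °C), much faster at iodine than at bromine, gives (3-bromo-2,6-dimethoxyphenyl)magnesium chloride F6.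
  - Acylation of F6 with 7 (0 °C → rt) gives 10.

**Step 7.**
- **What may go wrong:** oxidative addition to the electron-rich, hindered bromide may be slow, so that copper-mediated oxidative homocoupling of the alkyne takes over.
- **Fallback:** it sets out from 10 and returns at 18. A copper-catalysed aromatic Finkelstein exchange (CuI, NaI, trans-N,N'-dimethylcyclohexane-1,2-diamine, dioxane, 110 °C) converts 10 into 1-(3-iodo-2,6-dimethoxyphenyl)-9-(3,4-dimethoxyphenyl)nonan-1-one F7. This iodide should couple with 17 under standard Sonogashira conditions (Pd(PPh3)2Cl2, CuI, Et3N, rt) to give 18.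

**Step 10.**
- **What may go wrong:** cleavage of the eight ethers may stop short, and the freed catechols may be lost by air oxidation during work-up and chromatography.
- **Fallback:** it sets out from 21 and returns at 22. After BBr3 treatment the crude polyphenol is acetylated at once (Ac2O, pyridine, DMAP) to the air-stable giganteone A octaacetate F8. This can be purified on silica, with any partly methylated material separated and recycled, and is then deacetylated by acidic methanolysis (HCl, MeOH, argon) to 22.

**Step 6.**
- **What may go wrong:** the acetylide formed from the alkyne C–H may attack a second amide molecule, and acylation may be incomplete because base is consumed.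
- **Fallback:** it sets out from 11 and returns at 17, masking the acidic C–H.
  - Treatment of 11 with LDA (2.2 equiv, THF, −78 °C), then Me3SiCl and acidic work-up gives 11-(trimethylsilyl)undec-10-ynoic acid F9.
  - Amide formation as in step 5 gives N-methoxy-N-methyl-11-(trimethylsilyl)undec-10-ynamide F10.
  - Addition of 15 (1.2 equiv) gives 1-(2,6-dimethoxyphenyl)-11-(trimethylsilyl)undec-10-yn-1-one F11.
  - K2CO3 in MeOH removes the silyl group to give 17.

## Further compounds

F1 | step 8 | 9-(2-bromo-4,5-dimethoxyphenyl)-N-methoxy-N-methylnonanamide | COc1cc(Br)c(CCCCCCCCC(=O)N(C)OC)cc1OC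
F2 | step 8 | 9-(2-bromo-4,5-dimethoxyphenyl)-1-(2,6-dimethoxyphenyl)nonan-1-one | COc1cc(Br)c(CCCCCCCCC(=O)c2c(OC)cccc2OC)cc1OC
F3 | step 8 | 1-(2,6-dimethoxyphenyl)-9-[4,5-dimethoxy-2-(4,4,5,5-tetramethyl-1,3,2-dioxaborolan-2-yl)phenyl]nonan-1-one | COc1cc(B2OC(C)(C)C(C)(C)O2)c(CCCCCCCCC(=O)c2c(OC)cccc2OC)cc1OC
F4 | step 4 | 2-iodo-1,3-dimethoxybenzene | COc1cccc(OC)c1I
F5 | step 4 | 1-bromo-3-iodo-2,4-dimethoxybenzene | COc1ccc(Br)c(OC)c1I
F6 | step 4 | (3-bromo-2,6-dimethoxyphenyl)magnesium chloride | COc1ccc(Br)c(OC)c1[Mg]Cl
F7 | step 7 | 1-(3-iodo-2,6-dimethoxyphenyl)-9-(3,4-dimethoxyphenyl)nonan-1-one | COc1ccc(I)c(OC)c1C(=O)CCCCCCCCc1ccc(OC)c(OC)c1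
F8 | step 10 | giganteone A octaacetate | CC(=O)Oc1cccc(OC(C)=O)c1C(=O)CCCCCCCCc1cc(OC(C)=O)c(OC(C)=O)cc1-c1ccc(OC(C)=O)c(C(=O)CCCCCCCCc2ccc(OC(C)=O)c(OC(C)=O)c2)c1OC(C)=O
F9 | step 6 | 11-(trimethylsilyl)undec-10-ynoic acid | C[Si](C)(C)C#CCCCCCCCCC(=O)O
F10 | step 6 | N-methoxy-N-methyl-11-(trimethylsilyl)undec-10-ynamide | C[Si](C)(C)C#CCCCCCCCCC(=O)N(C)OC
F11 | step 6 | 1-(2,6-dimethoxyphenyl)-11-(trimethylsilyl)undec-10-yn-1-one | C[Si](C)(C)C#CCCCCCCCCC(=O)c1c(OC)cccc1OC
A1 | alternative 1 | methyl 9-{2-[3-(1-{[tert-butyl(dimethyl)silyl]oxy}-9-(3,4-dimethoxyphenyl)nonyl)-4-ethoxy-2-hydroxyphenyl]-4,5-dimethoxyphenyl}nonanoate (racemic) | COC(=O)CCCCCCCCc1cc(OC)c(OC)cc1-c1ccc(OCC)c(C(O[Si](C)(C)C(C)(C)C)CCCCCCCCc2ccc(OC)c(OC)c2)c1O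
A2 | alternative 1 | methyl 9-{2-[(1E)-4-diazo-3-oxobut-1-en-1-yl]-4,5-dimethoxyphenyl}nonanoate | COC(=O)CCCCCCCCc1cc(OC)c(OC)cc1/C=C/C(=O)C=[N+]=[N-]
A3 | alternative 1 | tert-butyl{[11-(3,4-dimethoxyphenyl)-1-ethoxyundec-1-yn-3-yl]oxy}dimethylsilane (racemic) | CCOC#CC(O[Si](C)(C)C(C)(C)C)CCCCCCCCc1ccc(OC)c(OC)c1
A4 | alternative 2 | 1-(2,6-dimethoxyphenyl)-8-(3,8,9-trimethoxy-6H-benzo[c]chromen-6-yl)octan-1-one (racemic) | COc1ccc2c(c1)OC(CCCCCCCC(=O)c1c(OC)cccc1OC)c1cc(OC)c(OC)cc12
A5 | alternative 2 | 2-(3,4-dimethoxyphenyl)-5-methoxyphenol | COc1ccc(-c2ccc(OC)c(OC)c2)c(O)c1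
A6 | alternative 2 | 9-(2,6-dimethoxyphenyl)-9-oxononanal | O=CCCCCCCCC(=O)c1c(OC)cccc1OC
A7 | alternative 3 | 1-(2,6-dihydroxyphenyl)-9-(2-{3-[9-(3,4-dimethoxyphenyl)nonanoyl]-2,4-dimethoxyphenyl}-4,5-dimethoxyphenyl)nonan-1-one | O=C(CCCCCCCCc1cc(OC)c(OC)cc1-c1ccc(OC)c(C(=O)CCCCCCCCc2ccc(OC)c(OC)c2)c1OC)c1c(O)cccc1O
A8 | alternative 3 | methyl 3-{[tert-butyl(dimethyl)silyl]oxy}-15-(2-{3-[9-(3,4-dimethoxyphenyl)nonanoyl]-2,4-dimethoxyphenyl}-4,5-dimethoxyphenyl)-5,7-dioxopentadecanoate (racemic) | COC(=O)CC(O[Si](C)(C)C(C)(C)C)CC(=O)CC(=O)CCCCCCCCc1cc(OC)c(OC)cc1-c1ccc(OC)c(C(=O)CCCCCCCCc2ccc(OC)c(OC)c2)c1OC
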